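## Structural features

The target is a depsidone: two benzene rings, ring A and ring B, joined by a diaryl ether oxygen and by an aryl ester, which together close a seven-membered dioxepinone. Ring A is pentasubstituted (a1 OMe, a2 H, a3 Me, a4 ester carbonyl, a5 ether oxygen, a6 OH). Ring B is hexasubstituted (b1 ether oxygen, b2 ester oxygen, b3 Me, b4 OH, b5 lactone carbonyl, b6 lactol carbon) and carries a fused 3-hydroxyphthalide. The lactol carbon on b6 is the only stereocentre (R, by CIP analysis of the SMILES) and has no stereogenic neighbour; it epimerises through the ring-opened formyl carboxylate as soon as base or water is present. Other fragile groups are the aryl ester of the seven-membered ring, the electron-rich para-dioxygenated ring B and, along the way, a dimethyl acetal next to a hydroxymethyl or carboxyl group. The real difficulties are the regiocontrolled construction of ring B, the diaryl ether between two doubly ortho-substituted carbons, and the delivery of one configuration at a labile lactol. Ring B has its oxygens b1 and b4 para to each other, with O and Me (b2, b3) on one flank and two carbon substituents (b5, b6) on the other. This is the pattern that a squarate-derived 4-alkenyl-4-oxycyclobutenone gives on ring expansion, with b1 and b4 differentiated from the start.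

## Logic of the disconnections

30 to 29. The three O–acyl bonds are cut (two aryl propionates and the acylal propionate). The free lactol cannot be carried through basic or aqueous steps, so it is unveiled last from a configurationally stable acylal. The stereochemical problem moves to 29, which can be purified and stored. The forward step must cleave at the acyl carbons only, in neutral organic medium, and spare the seven-membered aryl ester and the lactone.

29 to 28. The exocyclic O–acyl bond at the lactol carbon is cut, together with the two phenol O–acyl bonds. Racemic 28 interconverts its enantiomers by ring opening, so a chiral acyl-transfer catalyst can funnel all material into one acylal. No stereocentre then has to be carried through the route. The forward step needs racemisation faster than acylation and catalyst control over the uncatalysed background.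

28 to 26. The ester C–O bond between the ring A carboxyl carbon and the b2 oxygen is cut. Only the b2 hydroxyl can reach that carboxyl, so the closure is regiochemically unambiguous. The seven-membered ring opens to a diaryl ether acid. The forward step must activate a doubly ortho-substituted acid in the presence of free phenols and the lactol, at high dilution.

26 to 25 to 23. The two O–isopropyl bonds, the O–benzyl bond and the acetal O–methyl bond are cut, and both carboxyl groups are taken back to formyl groups. All ether groups answer to one Lewis acid and both aldehydes to one oxidant. The demand is that the acetal on b6 outlives the oxidation of b5, because b5 and b6 would otherwise lose their distinction, and that the aryl methyl ether survives BCl3.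

23 to 22 to 17 + 21. After a retro-oxidation at b5, the C–O bond between a5 and the b1 oxygen is cut. The b1 oxygen is already in place in 17, and the a5 bromide of 21 is activated by its ortho formyl group. This gives two monocyclic halves. The forward coupling joins two doubly ortho-substituted carbons and must use the phenoxide in preference to the primary alcohol.

21 to 20 to 19 to 18. The C–CHO bond at a4, the O–isopropyl bond at a6 and the C–Br bond at a5 are cut. Each group enters at the position set by the strongest director present. The formylation has to go para to methoxy although that position lies between bromine and methyl.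

17 to 16 to 15. The benzyl ether on b4 is removed and the two silyl ethers are restored. The b4 phenol must be capped before the b1 oxygen is set free, or a hydroquinone with two competing hydroxyls would result. Both silyl groups are removed later in one fluoride treatment, which also frees the arm for oxidation while the acetal is still intact.

15 to 12. The b4–b5 bond is cut (retro-6π) and the b4–b1 bond is restored (retro-4π). A hexasubstituted benzene is reduced to a cyclobutenone that already carries all six substituents in the correct order. The forward step needs outward rotation of the silyloxy group and nothing else but heat.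

12 to 9 + 6. The C–C bond between b1 (the carbinol carbon) and b6 (the alkenyl carbon) and the O–Si bond are cut. The addition must go to the ketone-type carbonyl of 9, and the alkenyllithium 10 must form and react with retention at low temperature. The arm carries a silyl ether and not a benzyl ether, so that it can be unveiled and oxidised before the Lewis-acid deprotection.

9 to 7, and 6 to 5 to 3 to 2 to 1. The C–CH3 bond of 9 is cut; in the chain the acetal C–O bonds, the C–Br bond and the O–Si bond are cut. All forward steps are standard functional-group chemistry.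

## Other disconnections considered

Alternative 1: The lactone C–O bond and the exocyclic acylal C–O bond are cut, taking the phthalide back to the ring B dialdehyde diacetate A2. In the forward step a chiral triazolium carbene with a quinone oxidant turns the formyl group on b5 into an acyl azolium, a carboxylate adds to the formyl group on b6, and the resulting alkoxide is acylated to give the (R)-triacetate A1.
- In favour: one catalytic step closes the lactone and sets the stereocentre, and the product is a stable acylal. Both arms could be carried at the same oxidation level from the ring expansion, which would remove the separate oxidations of steps 14 and 15.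
- Against: the catalyst must tell apart two formyl groups on a hexasubstituted ring, and the wrong choice gives the regioisomeric phthalide. Ortho-dialdehydes can also undergo carbene-mediated internal redox to a simple phthalide.
- Comparison: on step economy the alternative is the better plan by about two steps. On enantiocontrol the two are equal in kind, since both rely on a chiral acyl-transfer catalyst and end with a triester and an enzyme. On regiocontrol the chosen plan is better, because b5 and b6 are distinguished by construction in 12.

Alternative 2: The depside ester C–O bond and one C–C bond of ring A are cut, leading to the diketo-dioxinone A4 and the ring B bromophenol A5. On heating, A4 releases an acylketene that the b2 hydroxyl of A5 traps, and base-mediated aldol condensation then aromatises ring A to give the bromo depside A3.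
- In favour: the hindered ester forms under neutral conditions and ring A needs no arene chemistry. The ether would then be closed intramolecularly onto the b1 bromide; on this point the alternative is better than the intermolecular coupling of step 13.
- Against: the ring A that forms is an orsellinate. It lacks the a6 oxygen, so a late hydroxylation between two oxygens and a selective methylation would be needed. A5, the hexasubstituted ring, is not made by the key step and needs its own synthesis, and its two phenols must be told apart by the ketene.
- Comparison: both key steps are reliable ketene chemistry. The chosen plan spends its key step on the difficult ring and takes ring A from a simple phenol, so it should be shorter overall. Both need the same end game at the lactol.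

Alternative 3: The aryl ester C–O bond at b2 is cut back to a C–H bond, leading to the diaryl ether acid A7 with a free b4 phenol. A hypervalent iodine oxidant makes the ring A carboxyl attack b1 to give the spiro ketal lactone A8, and a Lewis acid shifts the acyloxy group to b2 with rearomatisation to give the depsidone aldehyde ester A6.
- In favour: the b2 oxygen need not be carried, so ring B is one substituent simpler and no isopropyl ether or BCl3 step is needed. The diaryl ether is made on a phenol with only one ortho substituent; on this point the alternative is better than the chosen plan.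
- Against: ring B must be dearomatised oxidatively in the presence of an electron-rich ring A and a free aldehyde. The shift must move the acyloxy and not the aryloxy group, and the quinol ketal can be lost to solvolysis. The allyl groups of A6 still have to be removed with zerovalent palladium before the same lactol end game.
- Comparison: step economy is about equal. The chosen plan is more predictable because every ring B substituent is placed by the cyclobutenone. The alternative is the more biomimetic.

Key step: step 7

Assumption: the free (R)-lactol is taken to keep its configuration only in base-free, non-aqueous medium at or below room temperature, and the enantiomer of the isothiourea that gives the (R)-acylal is to be assigned by a test on a model hydroxyphthalide.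

## Route

Step 1
Reactants: 1 (Z)-but-2-ene-1,4-diol
Product: 2 (Z)-4-[(tert-butyldiphenylsilyl)oxy]but-2-en-1-ol
Conditions: NaH (1.0 equiv), THF, 0 °C; then TBDPSCl (1.0 equiv), 0 °C to rt
Reagents that add atoms: tert-butyl(chloro)diphenylsilane CC(C)(C)[Si](Cl)(c1ccccc1)c1ccccc1
Why: One equivalent of NaH gives the sparingly soluble monoalkoxide, which is silylated once (monoprotection of a symmetric diol by O-silylation); the alkene geometry is untouched.

Step 2
Reactants: 2 (Z)-4-[(tert-butyldiphenylsilyl)oxy]but-2-en-1-ol
Product: 3 (Z)-4-[(tert-butyldiphenylsilyl)oxy]but-2-enal (any E isomer formed is equally usable)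
Conditions: TEMPO (2,2,6,6-tetramethylpiperidin-1-oxyl, cat.), PhI(OAc)2, CH2Cl2, rt
Reagents that add atoms: none
Why: Oxoammonium-mediated oxidation of the allylic alcohol stops at the aldehyde and tolerates the silyl ether; step 3 erases the alkene geometry, so Z to E drift does no harm.

Step 3
Reactants: 3 (Z)-4-[(tert-butyldiphenylsilyl)oxy]but-2-enal
Product: 5 (Z)-2-bromo-4-[(tert-butyldiphenylsilyl)oxy]but-2-enal, via dibromo aldehyde 4 (not isolated)
Conditions: Br2, CH2Cl2, −78 °C; then Et3N, −78 to 0 °C
Reagents that add atoms: bromine BrBr
Why: Bromine adds across the alkene and Et3N removes HBr from the alpha position by an E1cB path (bromination–dehydrobromination of an enal); the product should settle as the isomer with CHO trans to the CH2OSi group, that is Br cis to it.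

Step 4
Reactants: 5 (Z)-2-bromo-4-[(tert-butyldiphenylsilyl)oxy]but-2-enal
Product: 6 (Z)-[(3-bromo-4,4-dimethoxybut-2-en-1-yl)oxy](tert-butyl)diphenylsilane
Conditions: HC(OMe)3, MeOH, TsOH·H2O (cat.), rt; Et3N quench
Reagents that add atoms: trimethyl orthoformate COC(OC)OC; methanol CO
Why: Acid-catalysed acetalisation with the orthoformate as water scavenger; the alpha-bromine suppresses conjugate addition of methanol and the TBDPS ether should survive catalytic acid.

Step 5
Reactants: 7 diisopropyl squarate (3,4-diisopropoxycyclobut-3-ene-1,2-dione)
Product: 9 3-isopropoxy-4-methylcyclobut-3-ene-1,2-dione, via lithium alkoxide 8 (not isolated)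
Conditions: MeLi, THF, −78 °C; then (CF3CO)2O, −78 °C to rt
Reagents that add atoms: methyllithium [Li]C
Why: MeLi adds 1,2 to one carbonyl; trifluoroacetylation of the alkoxide triggers ionisation and loss of one isopropyl group, the standard conversion of a squarate ester into a 3-alkoxy-4-alkylcyclobutenedione.

Step 6
Reactants: 6 (Z)-[(3-bromo-4,4-dimethoxybut-2-en-1-yl)oxy](tert-butyl)diphenylsilane; 9 3-isopropoxy-4-methylcyclobut-3-ene-1,2-dione
Product: 12 4-[(tert-butyldimethylsilyl)oxy]-4-{(E)-4-[(tert-butyldiphenylsilyl)oxy]-1,1-dimethoxybut-2-en-2-yl}-3-isopropoxy-2-methylcyclobut-2-en-1-one (racemic), via alkenyllithium 10 (not isolated), via lithium alkoxide 11 (not isolated)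
Conditions: t-BuLi (2.0 equiv), THF, −78 °C; then 9, −78 °C; then TBSOTf, −78 to −20 °C; Et3N quench
Reagents that add atoms: tert-butyldimethylsilyl trifluoromethanesulfonate CC(C)(C)[Si](C)(C)OS(=O)(=O)C(F)(F)F
Why: Br–Li exchange proceeds with retention; the alkenyllithium adds to the ketone-type carbonyl of 9 (the one next to C–OiPr, not the vinylogous ester carbonyl) and the tertiary alkoxide is silylated in the same flask before it can meet free silyl triflate and the acetal together. The new quaternary centre is racemic and is destroyed in step 7.

Step 7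
Reactants: 12 4-[(tert-butyldimethylsilyl)oxy]-4-{(E)-4-[(tert-butyldiphenylsilyl)oxy]-1,1-dimethoxybut-2-en-2-yl}-3-isopropoxy-2-methylcyclobut-2-en-1-one
Product: 15 4-[(tert-butyldimethylsilyl)oxy]-2-{[(tert-butyldiphenylsilyl)oxy]methyl}-3-(dimethoxymethyl)-5-isopropoxy-6-methylphenol, via dienylketene 13 (not isolated), via cyclohexadienone 14 (not isolated)
Conditions: toluene (degassed, 0.02 M), 110 °C
Reagents that add atoms: none
Why: Thermal conrotatory 4π opening of the cyclobutenone cleaves the bond between the carbonyl carbon and the silyloxy-bearing carbon; the silyloxy group rotates outward, which puts the alkenyl group on the same side as the ketene in 13. Disrotatory 6π electrocyclisation then joins the ketene carbon to the alkene terminus that carries CH2OSi, closing the six-membered carbocycle as 14, and enolisation gives phenol 15. The closest known reaction type is the Moore rearrangement of a 4-alkenyl-4-oxycyclobutenone. Ring B closes by an all-carbon 6π electrocyclic process, not by a polar cyclisation. No stereocentre is created: the quaternary carbon of 12 becomes b1 and the sp3 carbon of 14 is lost on tautomerisation. Two selectivities are needed: torquoselectivity, secured by the strong outward preference of an oxygen donor on the sp3 carbon, and the placement of methyl and isopropoxy, secured in step 6 by addition to the non-vinylogous carbonyl. The ketene carbonyl should emerge as the free phenol (b4) and the silylated oxygen as its para partner (b1), so the two oxygens are differentiated. The CH2OSi group lies on the inside of the closing triene, which may slow the closure but cannot redirect it.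

Step 8
Reactants: 15 4-[(tert-butyldimethylsilyl)oxy]-2-{[(tert-butyldiphenylsilyl)oxy]methyl}-3-(dimethoxymethyl)-5-isopropoxy-6-methylphenol
Product: 16 1-(benzyloxy)-4-[(tert-butyldimethylsilyl)oxy]-2-{[(tert-butyldiphenylsilyl)oxy]methyl}-3-(dimethoxymethyl)-5-isopropoxy-6-methylbenzene
Conditions: BnBr, K2CO3, acetone, rt to 50 °C
Reagents that add atoms: benzyl bromide BrCc1ccccc1
Why: Williamson etherification of the only free phenol; capping b4 now prevents a hydroquinone with two competing hydroxyls from appearing in step 9.

Step 9
Reactants: 16 1-(benzyloxy)-4-[(tert-butyldimethylsilyl)oxy]-2-{[(tert-butyldiphenylsilyl)oxy]methyl}-3-(dimethoxymethyl)-5-isopropoxy-6-methylbenzene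
Product: 17 4-(benzyloxy)-2-(dimethoxymethyl)-3-(hydroxymethyl)-6-isopropoxy-5-methylphenol
Conditions: Bu4NF (3 equiv), THF, 0 °C to rt; pH 7 buffer work-up, argon
Reagents that add atoms: none
Why: Fluoride cleaves both the aryl Si–O and the primary alkyl Si–O bond, while benzyl, isopropyl and acetal groups are inert; neutral work-up keeps the hydroxy acetal from closing to a cyclic acetal.

Step 10
Reactants: 18 creosol (2-methoxy-4-methylphenol)
Product: 19 2-bromo-6-methoxy-4-methylphenol
Conditions: NBS, i-Pr2NH (cat.), CH2Cl2, 0 °C
Reagents that add atoms: N-bromosuccinimide O=C1CCC(=O)N1Br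
Why: Amine-catalysed ortho-bromination of a phenol; the para position is blocked by methyl and the other ortho position by methoxy, so bromine should enter the one free ortho position (a5).

Step 11
Reactants: 19 2-bromo-6-methoxy-4-methylphenol
Product: 20 1-bromo-2-isopropoxy-3-methoxy-5-methylbenzene
Conditions: 2-bromopropane, K2CO3, DMF, 60 °C
Reagents that add atoms: 2-bromopropane CC(C)Br
Why: Williamson etherification; the isopropyl ether is chosen because it should tolerate TiCl4 at low temperature and falls to BCl3 together with the isopropyl ether on ring B.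

Step 12
Reactants: 20 1-bromo-2-isopropoxy-3-methoxy-5-methylbenzene
Product: 21 2-bromo-3-isopropoxy-4-methoxy-6-methylbenzaldehyde
Conditions: Cl2CHOMe, TiCl4, CH2Cl2, −78 to 0 °C; then H2O
Reagents that add atoms: dichloromethyl methyl ether COC(Cl)Cl; water O
Why: Rieche formylation (electrophilic aromatic substitution) para to the methoxy group and ortho to methyl; the flanked, twisted isopropoxy group is the weaker director and its para position is blocked.

Step 13
Reactants: 17 4-(benzyloxy)-2-(dimethoxymethyl)-3-(hydroxymethyl)-6-isopropoxy-5-methylphenol; 21 2-bromo-3-isopropoxy-4-methoxy-6-methylbenzaldehyde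
Product: 22 2-[4-(benzyloxy)-2-(dimethoxymethyl)-3-(hydroxymethyl)-6-isopropoxy-5-methylphenoxy]-3-isopropoxy-4-methoxy-6-methylbenzaldehyde
Conditions: CuI (20 mol%), picolinic acid (40 mol%), K3PO4, DMSO, 90 °C, argon
Reagents that add atoms: none
Why: Ullmann-type C–O coupling with monovalent copper; the ortho formyl group activates the bromide, and K3PO4 ionises only the phenol, so the primary alcohol should not be arylated.

Step 14
Reactants: 22 2-[4-(benzyloxy)-2-(dimethoxymethyl)-3-(hydroxymethyl)-6-isopropoxy-5-methylphenoxy]-3-isopropoxy-4-methoxy-6-methylbenzaldehyde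
Product: 23 2-[4-(benzyloxy)-2-(dimethoxymethyl)-3-formyl-6-isopropoxy-5-methylphenoxy]-3-isopropoxy-4-methoxy-6-methylbenzaldehyde
Conditions: Dess–Martin periodinane (1,1,1-triacetoxy-1,1-dihydro-1,2-benziodoxol-3(1H)-one), NaHCO3, CH2Cl2, 0 °C to rt
Reagents that add atoms: none
Why: Dess–Martin oxidation of the benzylic alcohol under buffered, non-acidic conditions that leave the dimethyl acetal intact.

Step 15
Reactants: 23 2-[4-(benzyloxy)-2-(dimethoxymethyl)-3-formyl-6-isopropoxy-5-methylphenoxy]-3-isopropoxy-4-methoxy-6-methylbenzaldehyde
Product: 25 2-{[7-(benzyloxy)-5-isopropoxy-3-methoxy-6-methyl-1-oxo-1,3-dihydro-2-benzofuran-4-yl]oxy}-3-isopropoxy-4-methoxy-6-methylbenzoic acid (racemic), via diacid acetal 24 (not isolated)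
Conditions: NaClO2, NaH2PO4, 2-methyl-2-butene, t-BuOH/THF/H2O, 0 °C to rt; then aq. citric acid (pH 3), rt
Reagents that add atoms: sodium chlorite [Na+].[O-]Cl=O
Why: Pinnick oxidation of both aryl aldehydes with a chlorine scavenger. On acidification the new carboxyl on b5 should capture the neighbouring acetal carbon with loss of methanol, giving a methoxyphthalide that stores b6 at the aldehyde level. The acetal must not hydrolyse before b5 is oxidised, so the oxidation is run cold and only then acidified.

Step 16
Reactants: 25 2-{[7-(benzyloxy)-5-isopropoxy-3-methoxy-6-methyl-1-oxo-1,3-dihydro-2-benzofuran-4-yl]oxy}-3-isopropoxy-4-methoxy-6-methylbenzoic acid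
Product: 26 3-hydroxy-4-methoxy-6-methyl-2-[(3,5,7-trihydroxy-6-methyl-1-oxo-1,3-dihydro-2-benzofuran-4-yl)oxy]benzoic acid (racemic)
Conditions: BCl3 (excess), pentamethylbenzene, CH2Cl2, −78 to 0 °C; then THF/H2O
Reagents that add atoms: water O
Why: BCl3 dealkylates both isopropyl ethers and the benzyl ether (cation trapped by pentamethylbenzene) and ionises the methoxy acetal; aqueous work-up gives the lactol. The aryl methyl ether has no ortho carbonyl and should be retained.

Step 17
Reactants: 26 3-hydroxy-4-methoxy-6-methyl-2-[(3,5,7-trihydroxy-6-methyl-1-oxo-1,3-dihydro-2-benzofuran-4-yl)oxy]benzoic acid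
Product: 28 racemic depsidone lactol (the target constitution with the b6 lactol carbon unassigned), via mixed trifluoroacetic anhydride 27 (not isolated)
Conditions: (CF3CO)2O, toluene (0.005 M), 0 °C to rt; then THF/H2O
Reagents that add atoms: none
Why: Mixed-anhydride lactonisation at high dilution; only the b2 hydroxyl can reach the activated ring A carboxyl, so the seven-membered aryl ester should close selectively. Transient trifluoroacetates of the other hydroxyls are hydrolysed in the work-up.

Step 18
Reactants: 28 racemic depsidone lactol
Product: 29 (R)-tripropionate of the target (propionyl on the a6 oxygen, the b4 oxygen and the lactol oxygen)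
Conditions: (EtCO)2O (5 equiv), HyperBTM [cis-3-isopropyl-2-phenyl-3,4-dihydro-2H-pyrimido[2,1-b][1,3]benzothiazole] (10 mol%, whichever enantiomer leads to the (R)-acylal), i-Pr2NEt, CHCl3, 0 °C to rt
Reagents that add atoms: propionic anhydride CCC(=O)OC(=O)CC
Why: Lewis-base-catalysed acylative dynamic kinetic resolution: i-Pr2NEt interconverts the lactol enantiomers through the open formyl carboxylate, and the chiral acyl isothiouronium ion acylates one of them faster, so the catalyst sets the lactol stereocentre. Both phenols are acylated in the same flask without stereochemical consequence.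

Step 19
Reactants: 29 (R)-tripropionate of the target
Product: 30 target, (R)-lactol depsidone CNP0211607.1
Conditions: Novozym 435 (immobilised Candida antarctica lipase B), n-BuOH, THF/t-BuOMe, 30 °C; filtration, evaporation below 25 °C
Reagents that add atoms: none
Why: Lipase-catalysed transesterification to butanol cleaves the three propionates at the acyl carbon, so the C–O bond at the stereocentre is never broken. The base-free organic medium avoids ring opening of the lactol and leaves the hindered seven-membered aryl ester alone.

## Compound list

1 | (Z)-but-2-ene-1,4-diol | OC/C=C\CO | starting material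
2 | (Z)-4-[(tert-butyldiphenylsilyl)oxy]but-2-en-1-ol | OC/C=C\CO[Si](c1ccccc1)(c1ccccc1)C(C)(C)C | intermediate
3 | (Z)-4-[(tert-butyldiphenylsilyl)oxy]but-2-enal | O=C/C=C\CO[Si](c1ccccc1)(c1ccccc1)C(C)(C)C | intermediate
4 | 2,3-dibromo-4-[(tert-butyldiphenylsilyl)oxy]butanal (racemic diastereomers, centres destroyed on elimination) | O=CC(Br)C(Br)CO[Si](c1ccccc1)(c1ccccc1)C(C)(C)C | intermediate (not isolated)
5 | (Z)-2-bromo-4-[(tert-butyldiphenylsilyl)oxy]but-2-enal | O=C/C(Br)=C/CO[Si](c1ccccc1)(c1ccccc1)C(C)(C)C | intermediate
6 | (Z)-[(3-bromo-4,4-dimethoxybut-2-en-1-yl)oxy](tert-butyl)diphenylsilane | COC(OC)/C(Br)=C/CO[Si](c1ccccc1)(c1ccccc1)C(C)(C)C | intermediate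
7 | diisopropyl squarate | CC(C)OC1=C(OC(C)C)C(=O)C1=O | starting material
8 | lithium 2,3-diisopropoxy-1-methyl-4-oxocyclobut-2-en-1-olate (racemic) | [Li+].[O-]C1(C)C(OC(C)C)=C(OC(C)C)C1=O | intermediate (not isolated)
9 | 3-isopropoxy-4-methylcyclobut-3-ene-1,2-dione | CC1=C(OC(C)C)C(=O)C1=O | intermediate
10 | {(E)-4-[(tert-butyldiphenylsilyl)oxy]-1,1-dimethoxybut-2-en-2-yl}lithium (Li cis to CH2OSi) | [Li]/C(C(OC)OC)=C\CO[Si](c1ccccc1)(c1ccccc1)C(C)(C)C | intermediate (not isolated)
11 | lithium alkoxide of the carbinol corresponding to 12 (racemic, one enantiomer drawn) | CC1=C(OC(C)C)[C@@]([O-])(/C(C(OC)OC)=C\CO[Si](c2ccccc2)(c2ccccc2)C(C)(C)C)C1=O.[Li+] | intermediate (not isolated)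
12 | 4-[(tert-butyldimethylsilyl)oxy]-4-{(E)-4-[(tert-butyldiphenylsilyl)oxy]-1,1-dimethoxybut-2-en-2-yl}-3-isopropoxy-2-methylcyclobut-2-en-1-one (racemic, one enantiomer drawn) | CC1=C(OC(C)C)[C@@](O[Si](C)(C)C(C)(C)C)(/C(C(OC)OC)=C\CO[Si](c2ccccc2)(c2ccccc2)C(C)(C)C)C1=O | intermediate
13 | (3Z,5E)-4-[(tert-butyldimethylsilyl)oxy]-7-[(tert-butyldiphenylsilyl)oxy]-5-(dimethoxymethyl)-3-isopropoxy-2-methylhepta-1,3,5-trien-1-one | O=C=C(C)/C(OC(C)C)=C(O[Si](C)(C)C(C)(C)C)\C(C(OC)OC)=C/CO[Si](c1ccccc1)(c1ccccc1)C(C)(C)C | intermediate (not isolated)
14 | 4-[(tert-butyldimethylsilyl)oxy]-6-{[(tert-butyldiphenylsilyl)oxy]methyl}-5-(dimethoxymethyl)-3-isopropoxy-2-methylcyclohexa-2,4-dien-1-one (racemic) | O=C1C(C)=C(OC(C)C)C(O[Si](C)(C)C(C)(C)C)=C(C(OC)OC)C1CO[Si](c2ccccc2)(c2ccccc2)C(C)(C)C | intermediate (not isolated)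
15 | 4-[(tert-butyldimethylsilyl)oxy]-2-{[(tert-butyldiphenylsilyl)oxy]methyl}-3-(dimethoxymethyl)-5-isopropoxy-6-methylphenol | COC(OC)c1c(O[Si](C)(C)C(C)(C)C)c(OC(C)C)c(C)c(O)c1CO[Si](c2ccccc2)(c2ccccc2)C(C)(C)C | intermediate
16 | 1-(benzyloxy)-4-[(tert-butyldimethylsilyl)oxy]-2-{[(tert-butyldiphenylsilyl)oxy]methyl}-3-(dimethoxymethyl)-5-isopropoxy-6-methylbenzene | COC(OC)c1c(O[Si](C)(C)C(C)(C)C)c(OC(C)C)c(C)c(OCc2ccccc2)c1CO[Si](c2ccccc2)(c2ccccc2)C(C)(C)C | intermediate
17 | 4-(benzyloxy)-2-(dimethoxymethyl)-3-(hydroxymethyl)-6-isopropoxy-5-methylphenol | COC(OC)c1c(O)c(OC(C)C)c(C)c(OCc2ccccc2)c1CO | intermediate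
18 | creosol (2-methoxy-4-methylphenol) | Cc1ccc(O)c(OC)c1 | starting material
19 | 2-bromo-6-methoxy-4-methylphenol | COc1cc(C)cc(Br)c1O | intermediate
20 | 1-bromo-2-isopropoxy-3-methoxy-5-methylbenzene | COc1cc(C)cc(Br)c1OC(C)C | intermediate
21 | 2-bromo-3-isopropoxy-4-methoxy-6-methylbenzaldehyde | COc1cc(C)c(C=O)c(Br)c1OC(C)C | intermediate
22 | 2-[4-(benzyloxy)-2-(dimethoxymethyl)-3-(hydroxymethyl)-6-isopropoxy-5-methylphenoxy]-3-isopropoxy-4-methoxy-6-methylbenzaldehyde | COC(OC)c1c(Oc2c(C=O)c(C)cc(OC)c2OC(C)C)c(OC(C)C)c(C)c(OCc2ccccc2)c1CO | intermediate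
23 | 2-[4-(benzyloxy)-2-(dimethoxymethyl)-3-formyl-6-isopropoxy-5-methylphenoxy]-3-isopropoxy-4-methoxy-6-methylbenzaldehyde | COC(OC)c1c(Oc2c(C=O)c(C)cc(OC)c2OC(C)C)c(OC(C)C)c(C)c(OCc2ccccc2)c1C=O | intermediate
24 | 2-[4-(benzyloxy)-3-carboxy-2-(dimethoxymethyl)-6-isopropoxy-5-methylphenoxy]-3-isopropoxy-4-methoxy-6-methylbenzoic acid | COC(OC)c1c(Oc2c(C(=O)O)c(C)cc(OC)c2OC(C)C)c(OC(C)C)c(C)c(OCc2ccccc2)c1C(=O)O | intermediate (not isolated)
25 | 2-{[7-(benzyloxy)-5-isopropoxy-3-methoxy-6-methyl-1-oxo-1,3-dihydro-2-benzofuran-4-yl]oxy}-3-isopropoxy-4-methoxy-6-methylbenzoic acid (racemic) | COC1OC(=O)c2c(OCc3ccccc3)c(C)c(OC(C)C)c(Oc3c(C(=O)O)c(C)cc(OC)c3OC(C)C)c12 | intermediate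
26 | 3-hydroxy-4-methoxy-6-methyl-2-[(3,5,7-trihydroxy-6-methyl-1-oxo-1,3-dihydro-2-benzofuran-4-yl)oxy]benzoic acid (racemic) | OC1OC(=O)c2c(O)c(C)c(O)c(Oc3c(C(=O)O)c(C)cc(OC)c3O)c12 | intermediate
27 | mixed anhydride of 26 (ring A carboxyl) with trifluoroacetic acid | OC1OC(=O)c2c(O)c(C)c(O)c(Oc3c(C(=O)OC(=O)C(F)(F)F)c(C)cc(OC)c3O)c12 | intermediate (not isolated)
28 | racemic depsidone lactol (ring A: a1 OMe, a3 Me, a6 OH; ring B: b3 Me, b4 OH, 3-hydroxyphthalide on b5/b6; a5–O–b1 ether, a4–CO–O–b2 ester) | COc1cc(C)c2c(c1O)Oc1c(c(C)c(O)c3c1C(O)OC3=O)OC2=O | intermediate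
29 | (R)-tripropionate of the target (propionates on a6–O, b4–O and the lactol oxygen) | COc1cc(C)c2c(c1OC(=O)CC)Oc1c(c(C)c(OC(=O)CC)c3c1[C@H](OC(=O)CC)OC3=O)OC2=O | intermediate
30 | target, (R)-lactol depsidone CNP0211607.1 | COc1cc(C)c2c(c1O)Oc1c(c(C)c(O)c3c1[C@H](O)OC3=O)OC2=O | target

## Step count and uncertain steps

Total: 19 steps. Longest linear sequence: 15 steps (steps 1–4, 6–9 and 13–19); steps 5 and 10–12 are convergent branches.

**Step 7 (key step).** The CH2OSi group points into the closing triene. If this slows the 6π closure, the long-lived ketene may be consumed by dimerisation or by addition of phenol already formed, and long heating favours oxidative loss of the aryl silyl group.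
Fallback, from 9 back to the route at 23: the arm carbon is left out of the ring expansion and added afterwards. 2-Bromo-3,3-dimethoxyprop-1-ene F1, the dimethyl acetal of 2-bromoacrolein, is lithiated, added to 9 and silylated as in step 6 to give 4-[(tert-butyldimethylsilyl)oxy]-4-(3,3-dimethoxyprop-1-en-2-yl)-3-isopropoxy-2-methylcyclobut-2-en-1-one F2, whose alkene terminus is unsubstituted. Thermolysis should give 4-[(tert-butyldimethylsilyl)oxy]-3-(dimethoxymethyl)-5-isopropoxy-6-methylphenol F3. Magnesium-mediated ortho-formylation (MgCl2, Et3N, paraformaldehyde) can enter only the free position b5 and gives 3-[(tert-butyldimethylsilyl)oxy]-2-(dimethoxymethyl)-6-hydroxy-4-isopropoxy-5-methylbenzaldehyde F4. Benzylation gives 6-(benzyloxy)-3-[(tert-butyldimethylsilyl)oxy]-2-(dimethoxymethyl)-4-isopropoxy-5-methylbenzaldehyde F5, and Bu4NF gives 6-(benzyloxy)-2-(dimethoxymethyl)-3-hydroxy-4-isopropoxy-5-methylbenzaldehyde F6. Coupling of F6 with 21 under the conditions of step 13 gives 23 directly, so step 14 falls away. This path is held in reserve because the formylation must enter a position flanked on both sides.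

**Step 13 (diaryl ether).** Both partners carry two ortho substituents, so formation of the copper aryl phenoxide may be too slow, and reduction of the bromide or decomposition of the aldehyde may take over.
Fallback, from 17 back to the route at 22: the coupling is changed to addition–elimination on an aryl fluoride, whose small leaving group lowers the steric demand and needs no metal. Commercial 5-fluorovanillin F7 is hydrogenolysed (H2, Pd/C, AcOH) to 2-fluoro-6-methoxy-4-methylphenol F8. Isopropylation as in step 11 gives 1-fluoro-2-isopropoxy-3-methoxy-5-methylbenzene F9, and formylation as in step 12 gives 2-fluoro-3-isopropoxy-4-methoxy-6-methylbenzaldehyde F10. The potassium phenoxide of 17 (K2CO3, DMF, 90 °C) should displace the fluoride ortho to the formyl group and give 22.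

**Step 18 (dynamic kinetic acylation).** Facial discrimination may be poor on a lactol whose neighbour b1 carries a bulky aryloxy group, or uncatalysed acylation may compete, so that the acylal forms with low enantiomeric purity.
Fallback, from 28 back to the route at 29: physical resolution. 28 is propionylated without a chiral catalyst ((EtCO)2O, pyridine, 4-(dimethylamino)pyridine) to the racemic tripropionate F15. This is separated on a chiral stationary phase into 29 and the (S)-tripropionate F16. F16 can be returned to 28 by the lipase of step 19, since the free lactol racemises with base.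

**Step 19 (lipase alcoholysis).** The two aryl propionates are flanked on both sides and may not be accepted by the enzyme, so deacylation may stop at partly acylated material. Forcing it with base or water would open the lactol and erase the stereocentre.
Fallback, from 28 back to the route at 30: the phenols are masked as silyl ethers, so that the enzyme has only the exposed acylal ester to cut. 28 is silylated (TBSOTf, 2,6-lutidine; any lactol silyl ether is cleaved by aqueous acetic acid in the work-up) to the racemic bis(tert-butyldimethylsilyl) ether F17. F17 undergoes the acylation of step 18 at the lactol only and gives the (R)-propionyl acylal bis(silyl ether) F18. HF·pyridine removes the aryl silyl groups to give the (R)-propionyl acylal diphenol F19, and the lipase alcoholysis of step 19 then cleaves the single propionate to 30.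

**Step 12 (formylation of ring A).** Attack may occur ortho instead of para to the methoxy group, at the other free position, or the isopropyl group may be lost under TiCl4.
Fallback, from 18 back to the route at 21: carbon first, bromine second. 18 is acetylated to 2-methoxy-4-methylphenyl acetate F11 and formylated para to methoxy (the acetoxy group is a weak director) to 5-formyl-2-methoxy-4-methylphenyl acetate F12. Deacetylation (K2CO3, MeOH) gives 5-hydroxy-4-methoxy-2-methylbenzaldehyde F13. The free phenol then directs bromine (NBS, i-Pr2NH cat.) to its only open ortho position, between OH and CHO, giving 2-bromo-3-hydroxy-4-methoxy-6-methylbenzaldehyde F14. Isopropylation as in step 11 gives 21.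

## Further compounds

F1 | step 7 | 2-bromo-3,3-dimethoxyprop-1-ene | COC(OC)C(Br)=C
F2 | step 7 | 4-[(tert-butyldimethylsilyl)oxy]-4-(3,3-dimethoxyprop-1-en-2-yl)-3-isopropoxy-2-methylcyclobut-2-en-1-one (racemic) | CC1=C(OC(C)C)C(O[Si](C)(C)C(C)(C)C)(C(=C)C(OC)OC)C1=O
F3 | step 7 | 4-[(tert-butyldimethylsilyl)oxy]-3-(dimethoxymethyl)-5-isopropoxy-6-methylphenol | COC(OC)c1cc(O)c(C)c(OC(C)C)c1O[Si](C)(C)C(C)(C)C
F4 | step 7 | 3-[(tert-butyldimethylsilyl)oxy]-2-(dimethoxymethyl)-6-hydroxy-4-isopropoxy-5-methylbenzaldehyde | COC(OC)c1c(C=O)c(O)c(C)c(OC(C)C)c1O[Si](C)(C)C(C)(C)C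
F5 | step 7 | 6-(benzyloxy)-3-[(tert-butyldimethylsilyl)oxy]-2-(dimethoxymethyl)-4-isopropoxy-5-methylbenzaldehyde | COC(OC)c1c(C=O)c(OCc2ccccc2)c(C)c(OC(C)C)c1O[Si](C)(C)C(C)(C)C
F6 | step 7 | 6-(benzyloxy)-2-(dimethoxymethyl)-3-hydroxy-4-isopropoxy-5-methylbenzaldehyde | COC(OC)c1c(C=O)c(OCc2ccccc2)c(C)c(OC(C)C)c1O
F7 | step 13 | 5-fluorovanillin (3-fluoro-4-hydroxy-5-methoxybenzaldehyde) | COc1cc(C=O)cc(F)c1O
F8 | step 13 | 2-fluoro-6-methoxy-4-methylphenol | COc1cc(C)cc(F)c1O
F9 | step 13 | 1-fluoro-2-isopropoxy-3-methoxy-5-methylbenzene | COc1cc(C)cc(F)c1OC(C)C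
F10 | step 13 | 2-fluoro-3-isopropoxy-4-methoxy-6-methylbenzaldehyde | COc1cc(C)c(C=O)c(F)c1OC(C)C
F11 | step 12 | 2-methoxy-4-methylphenyl acetate | COc1cc(C)ccc1OC(C)=O
F12 | step 12 | 5-formyl-2-methoxy-4-methylphenyl acetate | COc1cc(C)c(C=O)cc1OC(C)=O
F13 | step 12 | 5-hydroxy-4-methoxy-2-methylbenzaldehyde | COc1cc(C)c(C=O)cc1O
F14 | step 12 | 2-bromo-3-hydroxy-4-methoxy-6-methylbenzaldehyde | COc1cc(C)c(C=O)c(Br)c1O
F15 | step 18 | racemic tripropionate of the target | COc1cc(C)c2c(c1OC(=O)CC)Oc1c(c(C)c(OC(=O)CC)c3c1C(OC(=O)CC)OC3=O)OC2=O
F16 | step 18 | (S)-tripropionate | COc1cc(C)c2c(c1OC(=O)CC)Oc1c(c(C)c(OC(=O)CC)c3c1[C@@H](OC(=O)CC)OC3=O)OC2=O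
F17 | step 19 | racemic bis(tert-butyldimethylsilyl) ether of 28 (silyl on a6–O and b4–O) | COc1cc(C)c2c(c1O[Si](C)(C)C(C)(C)C)Oc1c(c(C)c(O[Si](C)(C)C(C)(C)C)c3c1C(O)OC3=O)OC2=O
F18 | step 19 | (R)-propionyl acylal bis(tert-butyldimethylsilyl) ether | COc1cc(C)c2c(c1O[Si](C)(C)C(C)(C)C)Oc1c(c(C)c(O[Si](C)(C)C(C)(C)C)c3c1[C@H](OC(=O)CC)OC3=O)OC2=O
F19 | step 19 | (R)-propionyl acylal diphenol | COc1cc(C)c2c(c1O)Oc1c(c(C)c(O)c3c1[C@H](OC(=O)CC)OC3=O)OC2=O
A1 | alternative 1 | (R)-acetoxyphthalide depsidone triacetate | COc1cc(C)c2c(c1OC(C)=O)Oc1c(c(C)c(OC(C)=O)c3c1[C@H](OC(C)=O)OC3=O)OC2=O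
A2 | alternative 1 | depsidone ring B dialdehyde diacetate | COc1cc(C)c2c(c1OC(C)=O)Oc1c(c(C)c(OC(C)=O)c(C=O)c1C=O)OC2=O
A3 | alternative 2 | bromo depside | Cc1cc(O)cc(O)c1C(=O)Oc1c(Br)c(C(OC)OC)c(C(=O)OCc2ccccc2)c(O)c1C
A4 | alternative 2 | 6-(2,4-dioxopentyl)-2,2-dimethyl-4H-1,3-dioxin-4-one | CC(=O)CC(=O)CC1=CC(=O)OC(C)(C)O1
A5 | alternative 2 | benzyl 3-bromo-2-(dimethoxymethyl)-4,6-dihydroxy-5-methylbenzoate | Cc1c(O)c(Br)c(C(OC)OC)c(C(=O)OCc2ccccc2)c1O
A6 | alternative 3 | depsidone aldehyde allyl ester | COc1cc(C)c2c(c1OCC=C)Oc1c(c(C)c(O)c(C(=O)OCC=C)c1C=O)OC2=O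
A7 | alternative 3 | diaryl ether acid with b2–H | COc1cc(C)c(C(=O)O)c(Oc2cc(C)c(O)c(C(=O)OCC=C)c2C=O)c1OCC=C
A8 | alternative 3 | spiro ketal lactone (cyclohexadienone) | COc1cc(C)c2c(c1OCC=C)OC1(OC2=O)C=C(C)C(=O)C(C(=O)OCC=C)=C1C=O
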